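## Retrosynthetic overview

1. The target is (R)-5,8-dihydroxy-2-pentadecylchroman-4-one (ring A = benzene ring, ring B = pyranone ring). The last operations are cleavage of the two aryl methyl ethers and, before that, a CuH-catalysed asymmetric 1,4-reduction of an achiral chromone, which sets C2.
2. Key disconnection: ring B is cut at C2–C3 and at C4–C4a. This gives an aryl oxocarbenium ion (O1=C2, carrying the pentadecyl chain) and the two-carbon ketene equivalent ethoxyacetylene. Both bonds form in one cationic formal [4+2] annulation, and dehydrogenation in the same flask leads to the chromone.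
3. Enabling feature: the ether oxygen O1 that links arene carbon C8a to C2. It makes C2 an oxocarbenium carbon and holds the new C4 cation next to C4a, the only free position ortho to O1 on ring A, which is flanked and activated by the C5 oxygen. C4a=C8a–O1=C2 is the four-atom partner.
4. The oxocarbenium precursor is the O-aryl O-pivaloyl acetal built from 2,5-dimethoxyphenol, hexadecanal and pivaloyl chloride. Ring A is bought; ring B is the only ring formed (step 3).

Key step: step 3

Assumption: (S)-DTBM-SEGPHOS is written in step 4 on the assumption that it delivers hydride to the C2 face that gives the (R) product; if a first run shows the opposite sense, (R)-DTBM-SEGPHOS is used under the same conditions.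

## Route

Step 1
Reactants: 1 hexadecanal; 2 pivaloyl chloride
Product: 3 1-chlorohexadecyl pivalate (racemic)
Conditions: ZnCl2 (2 mol%), CH2Cl2, −10 °C to rt
Reagents that add atoms: none
Why: ZnCl2-catalysed addition of an acyl chloride across an aldehyde C=O (1-chloroalkyl ester formation) is a standard entry to 1-chloroalkyl esters of aliphatic aldehydes and gives no co-product; the new centre is racemic and is erased later.

Step 2
Reactants: 4 2,5-dimethoxyphenol; 3 1-chlorohexadecyl pivalate
Product: 5 1-(2,5-dimethoxyphenoxy)hexadecyl pivalate (racemic)
Conditions: Cs2CO3, NaI (cat.), DMF, 0 °C to rt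
Reagents that add atoms: none
Why: Williamson-type O-alkylation of a phenoxide with a 1-chloroalkyl ester (acyloxyalkyl ether formation, as used for phenol prodrugs) should give the O-aryl O-acyl acetal, with the bulky pivalate suppressing acyl transfer to the phenoxide; the acetal centre is racemic.

Step 3
Reactants: 5 1-(2,5-dimethoxyphenoxy)hexadecyl pivalate; 6 ethoxyacetylene (solution in hexanes)
Product: 9 5,8-dimethoxy-2-pentadecyl-4H-chromen-4-one, via ethoxychromene 7 (not isolated), via ethoxychromenylium triflate 8 (not isolated)
Conditions: 6 (2 equiv), 2,6-di-tert-butyl-4-methylpyridine (1.5 equiv), CH2Cl2, −78 °C, then Me3SiOTf (1.2 equiv), −78 to −20 °C; volatiles removed; DDQ (1.3 equiv), CH2Cl2, 0 °C to rt; H2O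
Reagents that add atoms: water, O
Why: Proposed new method: Me3SiOTf should ionise the C–O bond to the pivalate (loss of the aryloxy group would leave a poorly stabilised acyloxy carbenium ion) to give the aryl oxocarbenium ion with O1 double-bonded to C2; the CH carbon of the ynol ether adds to C2 (C2–C3 bond), the resulting O-ethyl ketenium carbon C4 is attacked by arene carbon C4a (C4–C4a bond), and the hindered pyridine takes the proton to leave enol ether 7. The closest known reaction types are the oxa-Povarov formal [4+2] cycloaddition of aryl oxocarbenium ions with alkenes, the alkyne Povarov synthesis of quinolines from N-aryl iminium ions, and the Lewis acid addition of alkoxyacetylenes to acetals; new is the ynol ether as ketene equivalent, so that C4 arrives at the ketone oxidation level. Ring B closes as a six-membered ring by intramolecular Friedel–Crafts attack on the digonal ketenium carbon (6-exo-dig with respect to the C4=O π bond), with the C3=C4 bond staying inside the ring. The C2 stereocentre forms without control and is erased in the same flask, because DDQ abstracts the C2 hydride (allylic and α to O1) to give the aromatic 4-ethoxychromenylium salt 8, which water hydrolyses at C4 to chromone 9; C2 is set afresh in step 4. The step needs regioselective bond formation at both ends: the polarisation of the ynol ether directs its CH carbon to C2 and leaves the cation on C4, and C4a is the only unsubstituted position ortho to O1 and is activated by O1 and the C5 methoxy group. The ynol ether is present before the Lewis acid is added, so that the oxocarbenium ion should be intercepted before it loses a proton or alkylates a second arene.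

Step 4
Reactants: 9 5,8-dimethoxy-2-pentadecyl-4H-chromen-4-one
Product: 11 (R)-5,8-dimethoxy-2-pentadecylchroman-4-one, via silyl enol ether 10 (not isolated)
Conditions: Cu(OAc)2·H2O (5 mol%), (S)-DTBM-SEGPHOS (5.5 mol%), (EtO)2MeSiH (2.5 equiv), toluene, 0 °C to rt; then 1 M HCl, THF, 0 °C
Reagents that add atoms: none
Why: In this CuH-catalysed asymmetric conjugate reduction of a β,β-disubstituted enone, the bisphosphine-bound monovalent copper hydride delivers hydride to one enantiotopic face of C2 under ligand control, and trapping of the copper enolate as silyl enol ether 10 keeps the aryl ketone from 1,2-reduction until mild acid hydrolysis releases 11.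

Step 5
Reactants: 11 (R)-5,8-dimethoxy-2-pentadecylchroman-4-one
Product: 12 (R)-5,8-dihydroxy-2-pentadecylchroman-4-one
Conditions: BBr3 (6 equiv), CH2Cl2, −78 to 0 °C, argon; then H2O, 0 °C
Reagents that add atoms: none
Why: Lewis acid cleavage of aryl methyl ethers with BBr3 should free both phenols (the C5 ether assisted by chelation to the C4 carbonyl), while the secondary C2–O1 ether, a weakly basic vinylogous ester oxygen, and with it the C2 stereocentre should stay untouched at low temperature.

## Compound list

1 | hexadecanal | CCCCCCCCCCCCCCCC=O | starting material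
2 | pivaloyl chloride (2,2-dimethylpropanoyl chloride) | CC(C)(C)C(Cl)=O | starting material
3 | 1-chlorohexadecyl pivalate, racemic | CCCCCCCCCCCCCCCC(Cl)OC(=O)C(C)(C)C | intermediate
4 | 2,5-dimethoxyphenol | COc1ccc(OC)c(O)c1 | starting material
5 | 1-(2,5-dimethoxyphenoxy)hexadecyl pivalate, racemic | CCCCCCCCCCCCCCCC(OC(=O)C(C)(C)C)Oc1cc(OC)ccc1OC | intermediate
6 | ethoxyacetylene (ethoxyethyne) | CCOC#C | starting material
7 | 4-ethoxy-5,8-dimethoxy-2-pentadecyl-2H-chromene, racemic, formed in the flask | CCCCCCCCCCCCCCCC1C=C(OCC)c2c(OC)ccc(OC)c2O1 | intermediate
8 | 4-ethoxy-5,8-dimethoxy-2-pentadecylchromenylium triflate, formed in the flask | CCCCCCCCCCCCCCCc1cc(OCC)c2c(OC)ccc(OC)c2[o+]1.[O-]S(=O)(=O)C(F)(F)F | intermediate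
9 | 5,8-dimethoxy-2-pentadecyl-4H-chromen-4-one | CCCCCCCCCCCCCCCC1=CC(=O)c2c(OC)ccc(OC)c2O1 | intermediate
10 | (R)-4-{[diethoxy(methyl)silyl]oxy}-5,8-dimethoxy-2-pentadecyl-2H-chromene, formed in the flask | CCCCCCCCCCCCCCC[C@@H]1C=C(O[Si](C)(OCC)OCC)c2c(OC)ccc(OC)c2O1 | intermediate
11 | (R)-5,8-dimethoxy-2-pentadecylchroman-4-one | CCCCCCCCCCCCCCC[C@@H]1CC(=O)c2c(OC)ccc(OC)c2O1 | intermediate
12 | (R)-5,8-dihydroxy-2-pentadecylchroman-4-one | CCCCCCCCCCCCCCC[C@@H]1CC(=O)c2c(O)ccc(O)c2O1 | target

Total step count: 5
Longest linear sequence: 5 steps (1 → 3 → 5 → 9 → 11 → 12)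

## Steps most likely to fail

**Step 3 (key step, proposed new method).**
- What may go wrong: the ketenium ion may be consumed by further ynol ether (oligomerisation) or by attack of O1 on C4 (four-membered oxetenium ion, then alkyne–oxocarbenium metathesis with loss of the phenol) faster than by C4a. The oxocarbenium ion may also lose a proton to give the aryl enol ether.
- Fallback (known chemistry): it sets out from 4 and comes back to the route at 11, so that steps 2 to 4 are bypassed. Commercial methyl 3-oxooctadecanoate is reduced by Noyori asymmetric hydrogenation (RuCl2[(S)-BINAP], H2, MeOH) to methyl (S)-3-hydroxyoctadecanoate F1. Mitsunobu etherification of 4 with F1 (PPh3, DIAD, toluene, 0 °C) should give, with inversion at the carbinol carbon, methyl (R)-3-(2,5-dimethoxyphenoxy)octadecanoate F2. Saponification (LiOH, THF/H2O) should give (R)-3-(2,5-dimethoxyphenoxy)octadecanoic acid F3. Intramolecular Friedel–Crafts acylation (Eaton's reagent, P2O5 in MeSO3H, rt) should close ring B at the same arene carbon and give 11.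

**Step 4.**
- What may go wrong: poor facial selectivity, because the two substituents at C2 of the chromone (alkyl chain and ring oxygen) are differentiated mainly electronically; or slow 1,4-addition to the vinylogous ester with competing 1,2-reduction.
- Fallback: it sets out from 9 and comes back at 11. Asymmetric hydrogenation with a chiral Ru–NHC catalyst (Ru(cod)(2-methylallyl)2, the suitable antipode of the NHC salt SINpEt·HBF4, KOtBu, H2, hexane) should reduce the C2=C3 bond enantioselectively together with the ketone and give (2R)-5,8-dimethoxy-2-pentadecylchroman-4-ol F4 as a mixture of C4 epimers. Oxidation with Dess–Martin periodinane (CH2Cl2, rt) should return ketone 11 without touching C2.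

**Step 5.**
- What may go wrong: cleavage of the C2–O1 ring ether, or retro-oxa-Michael opening of ring B with loss of configuration, under the Lewis acid; air oxidation of the hydroquinone during work-up.
- Fallback: it sets out from 11 and comes back at 12. Oxidative demethylation of the para-dimethoxy arene ((NH4)2Ce(NO3)6, MeCN/H2O, 0 °C) should give (R)-2-pentadecyl-2,3-dihydro-4H-chromene-4,5,8-trione F5. Immediate reduction of this quinone (Na2S2O4, EtOAc/H2O, rt) should give 12 without any Lewis acid.

## Further compounds

F1 | step 3 | methyl (S)-3-hydroxyoctadecanoate | CCCCCCCCCCCCCCC[C@H](O)CC(=O)OC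
F2 | step 3 | methyl (R)-3-(2,5-dimethoxyphenoxy)octadecanoate | CCCCCCCCCCCCCCC[C@@H](Oc1cc(OC)ccc1OC)CC(=O)OC
F3 | step 3 | (R)-3-(2,5-dimethoxyphenoxy)octadecanoic acid | CCCCCCCCCCCCCCC[C@@H](Oc1cc(OC)ccc1OC)CC(O)=O
F4 | step 4 | (2R)-5,8-dimethoxy-2-pentadecylchroman-4-ol, mixture of C4 epimers | CCCCCCCCCCCCCCC[C@@H]1CC(O)c2c(OC)ccc(OC)c2O1
F5 | step 5 | (R)-2-pentadecyl-2,3-dihydro-4H-chromene-4,5,8-trione | CCCCCCCCCCCCCCC[C@@H]1CC(=O)C2=C(O1)C(=O)C=CC2=O
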